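**Retrosynthetic overview**
1. Feature used: O1 (on C8a) sits next to the C8 methoxy group and C3 carries oxygen. Ring A therefore maps onto symmetric 3,4,5-trimethoxyphenol: its OH becomes 5-OH, and the methoxy group beside the new acyl carbon becomes O1.
2. Ring C is the only ring made. O1–C2 is closed by ICl-induced 6-endo-dig attack of that methoxy oxygen on an aryl alkynyl ketone, with loss of CH3Cl and with iodine delivered to C3.
3. The ynone (C4–C3 bond) comes from a lithium arylacetylide and an ortho-pivaloyloxy benzaldehyde, followed by MnO2 oxidation.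
4. Ring A fragment: ortho-formylation and O-pivaloylation of 3,4,5-trimethoxyphenol. Ring B fragment: diphenylmethylene acetal of 2,3-dihydroxybenzaldehyde, then one-carbon homologation to the terminal alkyne.
5. End game: C3–I to C3–OMe with NaOMe and CuI (the pivalate is lost in the same flask), then hydrogenolysis of the acetal.

Key step: step 7

Remark: the ring B catechol is carried as a cyclic diphenylmethylene acetal, not as open-chain ethers, because a freely rotating 2'-alkoxy oxygen could compete for the activated alkyne by 5-endo-dig closure. Alcohol 10 is racemic, and its stereocentre is removed in step 6.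

**Route**

Step 1
Reactants: 1 3,4,5-trimethoxyphenol
Product: 2 6-hydroxy-2,3,4-trimethoxybenzaldehyde
Conditions: MgCl2, Et3N, (CH2O)n, MeCN, reflux; then 1 M HCl
Reagents that add atoms: paraformaldehyde (formaldehyde unit), C=O
Why: Casnati–Skattebøl ortho-formylation, in which the magnesium phenoxide directs formaldehyde to one of the two equivalent free ortho carbons and a second formaldehyde oxidises the hydroxymethyl group by hydride transfer.

Step 2
Reactants: 2 6-hydroxy-2,3,4-trimethoxybenzaldehyde; 3 pivaloyl chloride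
Product: 4 2-formyl-3,4,5-trimethoxyphenyl pivalate
Conditions: PivCl, Et3N, DMAP (cat.), CH2Cl2, 0 °C to rt
Reagents that add atoms: pivaloyl chloride (compound 3), CC(C)(C)C(Cl)=O
Why: DMAP-catalysed O-acylation of the phenol, which turns the future 5-oxygen into a non-nucleophilic, hindered ester and leaves the methoxy group on the other side of the formyl group as the only ortho oxygen able to close ring C.

Step 3
Reactants: 5 2,3-dihydroxybenzaldehyde; 6 dichlorodiphenylmethane
Product: 7 2,2-diphenyl-1,3-benzodioxole-4-carbaldehyde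
Conditions: Ph2CCl2 (1.3 equiv), Ph2O, 175 °C
Reagents that add atoms: dichlorodiphenylmethane (compound 6), ClC(Cl)(c1ccccc1)c1ccccc1
Why: Double O-alkylation of the catechol by the benzhydrylic dichloride (acetal formation with loss of HCl), a standard catechol protection that the aldehyde should tolerate.

Step 4
Reactants: 7 2,2-diphenyl-1,3-benzodioxole-4-carbaldehyde
Product: 8 4-ethynyl-2,2-diphenyl-1,3-benzodioxole
Conditions: dimethyl (1-diazo-2-oxopropyl)phosphonate, K2CO3, MeOH, 0 °C to rt
Reagents that add atoms: dimethyl (1-diazo-2-oxopropyl)phosphonate (Ohira–Bestmann reagent), CC(=O)C(=[N+]=[N-])P(=O)(OC)OC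
Why: Ohira–Bestmann modification of the Seyferth–Gilbert homologation, which converts a non-enolisable aryl aldehyde into the terminal alkyne in one step under conditions the acetal withstands.

Step 5
Reactants: 8 4-ethynyl-2,2-diphenyl-1,3-benzodioxole; 4 2-formyl-3,4,5-trimethoxyphenyl pivalate
Product: 10 2-[3-(2,2-diphenyl-1,3-benzodioxol-4-yl)-1-hydroxyprop-2-yn-1-yl]-3,4,5-trimethoxyphenyl pivalate (racemate), via lithium acetylide 9 (not isolated)
Conditions: 8 (1.15 equiv), n-BuLi (1.1 equiv), THF, −78 °C; then 4, −78 °C; AcOH in THF at −78 °C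
Reagents that add atoms: n-butyllithium, [Li]CCCC (its lithium is held only in intermediate 9; no atom of it remains in 10)
Why: 1,2-addition of a lithium acetylide to an aryl aldehyde, which is much faster at −78 °C than attack on the hindered pivalate; the new carbinol centre forms as a racemate and is erased in step 6, and the cold acidic quench should prevent pivaloyl transfer to the alkoxide.

Step 6
Reactants: 10 2-[3-(2,2-diphenyl-1,3-benzodioxol-4-yl)-1-hydroxyprop-2-yn-1-yl]-3,4,5-trimethoxyphenyl pivalate
Product: 11 2-[3-(2,2-diphenyl-1,3-benzodioxol-4-yl)prop-2-ynoyl]-3,4,5-trimethoxyphenyl pivalate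
Conditions: activated MnO2 (excess), CH2Cl2, rt
Reagents that add atoms: none
Why: MnO2 oxidation of a doubly activated (benzylic and propargylic) secondary alcohol to the ynone under neutral conditions that leave the ester and the acetal alone.

Step 7
Reactants: 11 2-[3-(2,2-diphenyl-1,3-benzodioxol-4-yl)prop-2-ynoyl]-3,4,5-trimethoxyphenyl pivalate
Product: 12 2-(2,2-diphenyl-1,3-benzodioxol-4-yl)-3-iodo-7,8-dimethoxy-4-oxo-4H-chromen-5-yl pivalate
Conditions: ICl (1.2 equiv, 1 M in CH2Cl2), CH2Cl2, −78 °C, dark; aq. Na2S2O3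
Reagents that add atoms: iodine monochloride, ICl
Why: ICl delivers an iodonium to the ynone triple bond, the lone pair of the methoxy oxygen beside the ketone opens it at the aryl-bearing β-carbon anti to iodine, and chloride then removes the methyl group of the aryl(methyl)oxonium ion by SN2 as CH3Cl, which makes the closure irreversible. The closest known reaction type is the ICl-induced demethylative iodocyclisation of 2-methoxyaryl alkynyl ketones to 3-iodochromones and 3-iodoflavones. Ring C closes in the 6-endo-dig mode (O1–C2), favoured over 5-exo because the ketone polarises the alkyne so that positive charge builds at the β-carbon, where the electron-rich benzodioxolyl group stabilises it; no stereocentre is formed. Three selectivities are needed: closure through the methoxy oxygen and not the other ortho oxygen, secured by the pivalate, whose oxygen lone pairs are delocalised into the ester carbonyl; no closure from ring B, secured because the 2'-oxygen is locked in the dioxole ring and could reach the ketone-bearing alkyne carbon only by building a second five-membered ring on the same C–O bond; and attack of the alkyne before the arenes, secured by low temperature, near-stoichiometric ICl and the fact that the only C–H of ring A is flanked by two oxygen substituents and lies meta to the ketone. Iodine ends on C3, the carbon that must carry the methoxy group.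

Step 8
Reactants: 12 2-(2,2-diphenyl-1,3-benzodioxol-4-yl)-3-iodo-7,8-dimethoxy-4-oxo-4H-chromen-5-yl pivalate
Product: 14 2-(2,2-diphenyl-1,3-benzodioxol-4-yl)-5-hydroxy-3,7,8-trimethoxy-4H-chromen-4-one, via iodophenol 13 (not isolated)
Conditions: NaOMe (6 equiv), CuI (30 mol%), MeOH–DMF (1:4), 100 °C, Ar; then 1 M HCl
Reagents that add atoms: sodium methoxide, [Na+].[O-]C
Why: Methoxide first transesterifies the aryl pivalate (giving the phenoxide of 13, which deactivates the pyranone towards ring opening), and the sp2 C3–I bond then undergoes Ullmann-type C–O coupling with methoxide mediated by monovalent copper, as used for methoxylation of iodoflavones.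

Step 9
Reactants: 14 2-(2,2-diphenyl-1,3-benzodioxol-4-yl)-5-hydroxy-3,7,8-trimethoxy-4H-chromen-4-one
Product: 15 5,2',3'-trihydroxy-3,7,8-trimethoxyflavone
Conditions: H2 (1 atm), 10% Pd/C, THF–MeOH, rt; filtration under Ar
Reagents that add atoms: none
Why: Hydrogenolysis of the two doubly benzylic C–O bonds of the diphenylmethylene acetal on palladium should free the catechol and give diphenylmethane, while the tetrasubstituted C2=C3 bond, the methyl ethers and the hydrogen-bonded 5-OH are not touched.

**Compound list**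
1 | 3,4,5-trimethoxyphenol | COc1cc(O)cc(OC)c1OC | starting material
2 | 6-hydroxy-2,3,4-trimethoxybenzaldehyde | COc1cc(O)c(C=O)c(OC)c1OC | intermediate
3 | pivaloyl chloride | CC(C)(C)C(Cl)=O | starting material
4 | 2-formyl-3,4,5-trimethoxyphenyl pivalate | COc1cc(OC(=O)C(C)(C)C)c(C=O)c(OC)c1OC | intermediate
5 | 2,3-dihydroxybenzaldehyde | O=Cc1cccc(O)c1O | starting material
6 | dichlorodiphenylmethane | ClC(Cl)(c1ccccc1)c1ccccc1 | starting material
7 | 2,2-diphenyl-1,3-benzodioxole-4-carbaldehyde | O=Cc1cccc2OC(c3ccccc3)(c3ccccc3)Oc12 | intermediate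
8 | 4-ethynyl-2,2-diphenyl-1,3-benzodioxole | C#Cc1cccc2OC(c3ccccc3)(c3ccccc3)Oc12 | intermediate
9 | lithium (2,2-diphenyl-1,3-benzodioxol-4-yl)acetylide (formed in the flask, not isolated) | [Li]C#Cc1cccc2OC(c3ccccc3)(c3ccccc3)Oc12 | intermediate
10 | 2-[3-(2,2-diphenyl-1,3-benzodioxol-4-yl)-1-hydroxyprop-2-yn-1-yl]-3,4,5-trimethoxyphenyl pivalate (racemate) | COc1cc(OC(=O)C(C)(C)C)c(C(O)C#Cc2cccc3OC(c4ccccc4)(c4ccccc4)Oc23)c(OC)c1OC | intermediate
11 | 2-[3-(2,2-diphenyl-1,3-benzodioxol-4-yl)prop-2-ynoyl]-3,4,5-trimethoxyphenyl pivalate | COc1cc(OC(=O)C(C)(C)C)c(C(=O)C#Cc2cccc3OC(c4ccccc4)(c4ccccc4)Oc23)c(OC)c1OC | intermediate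
12 | 2-(2,2-diphenyl-1,3-benzodioxol-4-yl)-3-iodo-7,8-dimethoxy-4-oxo-4H-chromen-5-yl pivalate | COc1cc(OC(=O)C(C)(C)C)c2c(=O)c(I)c(-c3cccc4OC(c5ccccc5)(c5ccccc5)Oc34)oc2c1OC | intermediate
13 | 2-(2,2-diphenyl-1,3-benzodioxol-4-yl)-5-hydroxy-3-iodo-7,8-dimethoxy-4H-chromen-4-one (present as its sodium phenoxide, not isolated) | COc1cc(O)c2c(=O)c(I)c(-c3cccc4OC(c5ccccc5)(c5ccccc5)Oc34)oc2c1OC | intermediate
14 | 2-(2,2-diphenyl-1,3-benzodioxol-4-yl)-5-hydroxy-3,7,8-trimethoxy-4H-chromen-4-one | COc1cc(O)c2c(=O)c(OC)c(-c3cccc4OC(c5ccccc5)(c5ccccc5)Oc34)oc2c1OC | intermediate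
15 | 5,2',3'-trihydroxy-3,7,8-trimethoxyflavone [2-(2,3-dihydroxyphenyl)-5-hydroxy-3,7,8-trimethoxy-4H-chromen-4-one] | COc1cc(O)c2c(=O)c(OC)c(-c3cccc(O)c3O)oc2c1OC | target

**Step count**
Total steps: 9. Longest linear sequence: 7 (steps 1, 2, 5, 6, 7, 8, 9; the ring B branch, steps 3, 4, 5–9, is equally long).

**Steps most likely to fail**

Step 7. The electrophile may iodinate the electron-rich arenes, may add across the alkyne as I–Cl without ring closure, or may open the acetal as a Lewis acid. The fallback separates ring closure from iodination and closes ring C through a free phenol; it sets out from 4 and comes back at 12. BCl3 in CH2Cl2 (−78 to 0 °C) should cleave only the methyl ether that chelates with the formyl group and give 2-formyl-3-hydroxy-4,5-dimethoxyphenyl pivalate F1. Addition of two equivalents of lithium acetylide 9 (the first deprotonates the phenol) in THF at −78 °C should give racemic 3-hydroxy-2-[3-(2,2-diphenyl-1,3-benzodioxol-4-yl)-1-hydroxyprop-2-yn-1-yl]-4,5-dimethoxyphenyl pivalate F2. MnO2 in CH2Cl2 should oxidise it to the ortho-hydroxyaryl ynone 3-hydroxy-2-[3-(2,2-diphenyl-1,3-benzodioxol-4-yl)prop-2-ynoyl]-4,5-dimethoxyphenyl pivalate F3. Catalytic DMAP in DMF should bring about the 6-endo oxa-Michael closure to 2-(2,2-diphenyl-1,3-benzodioxol-4-yl)-7,8-dimethoxy-4-oxo-4H-chromen-5-yl pivalate F4. Iodination at C3 with I2 and (NH4)2Ce(NO3)6 in MeCN should then give 12.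

Step 8. Reductive loss of iodine may outrun the C–O coupling, or methoxide may add at C2 and open ring C, after which reclosure through the freed 5-oxygen would scramble the ring A pattern. The fallback makes the C3–O bond through boron under weakly basic conditions and keeps the pivalate until the end; it sets out from 12 and comes back at 14. Miyaura borylation (B2pin2, PdCl2(dppf), KOAc, dioxane, 80 °C) should give 2-(2,2-diphenyl-1,3-benzodioxol-4-yl)-7,8-dimethoxy-4-oxo-3-(4,4,5,5-tetramethyl-1,3,2-dioxaborolan-2-yl)-4H-chromen-5-yl pivalate F5. Oxidation with NaBO3·4H2O in THF–H2O should give the flavonol 2-(2,2-diphenyl-1,3-benzodioxol-4-yl)-3-hydroxy-7,8-dimethoxy-4-oxo-4H-chromen-5-yl pivalate F6. O-methylation with MeI and K2CO3 in acetone should give 2-(2,2-diphenyl-1,3-benzodioxol-4-yl)-3,7,8-trimethoxy-4-oxo-4H-chromen-5-yl pivalate F7. Methanolysis of the ester (K2CO3, MeOH, rt) should then give 14.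

Step 5. The pivaloyl group may migrate from the phenol oxygen to the neighbouring benzylic alkoxide through a six-membered transition state, or the electron-rich propargylic alcohol may ionise on work-up. The fallback forms the ynone directly by acyl cross-coupling, so that no alkoxide is generated; it sets out from 4 and comes back at 11. Pinnick oxidation (NaClO2, NaH2PO4, 2-methyl-2-butene, t-BuOH–H2O) should give 2,3,4-trimethoxy-6-(pivaloyloxy)benzoic acid F8. Oxalyl chloride with catalytic DMF in CH2Cl2 should give 2,3,4-trimethoxy-6-(pivaloyloxy)benzoyl chloride F9. Acyl Sonogashira coupling of F9 with alkyne 8 (PdCl2(PPh3)2, CuI, Et3N, THF, rt) should then give 11.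

**Further compounds**
F1 | step 7 | 2-formyl-3-hydroxy-4,5-dimethoxyphenyl pivalate | COc1cc(OC(=O)C(C)(C)C)c(C=O)c(O)c1OC
F2 | step 7 | 3-hydroxy-2-[3-(2,2-diphenyl-1,3-benzodioxol-4-yl)-1-hydroxyprop-2-yn-1-yl]-4,5-dimethoxyphenyl pivalate (racemate) | COc1cc(OC(=O)C(C)(C)C)c(C(O)C#Cc2cccc3OC(c4ccccc4)(c4ccccc4)Oc23)c(O)c1OC
F3 | step 7 | 3-hydroxy-2-[3-(2,2-diphenyl-1,3-benzodioxol-4-yl)prop-2-ynoyl]-4,5-dimethoxyphenyl pivalate | COc1cc(OC(=O)C(C)(C)C)c(C(=O)C#Cc2cccc3OC(c4ccccc4)(c4ccccc4)Oc23)c(O)c1OC
F4 | step 7 | 2-(2,2-diphenyl-1,3-benzodioxol-4-yl)-7,8-dimethoxy-4-oxo-4H-chromen-5-yl pivalate | COc1cc(OC(=O)C(C)(C)C)c2c(=O)cc(-c3cccc4OC(c5ccccc5)(c5ccccc5)Oc34)oc2c1OC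
F5 | step 8 | 2-(2,2-diphenyl-1,3-benzodioxol-4-yl)-7,8-dimethoxy-4-oxo-3-(4,4,5,5-tetramethyl-1,3,2-dioxaborolan-2-yl)-4H-chromen-5-yl pivalate | COc1cc(OC(=O)C(C)(C)C)c2c(=O)c(B3OC(C)(C)C(C)(C)O3)c(-c3cccc4OC(c5ccccc5)(c5ccccc5)Oc34)oc2c1OC
F6 | step 8 | 2-(2,2-diphenyl-1,3-benzodioxol-4-yl)-3-hydroxy-7,8-dimethoxy-4-oxo-4H-chromen-5-yl pivalate | COc1cc(OC(=O)C(C)(C)C)c2c(=O)c(O)c(-c3cccc4OC(c5ccccc5)(c5ccccc5)Oc34)oc2c1OC
F7 | step 8 | 2-(2,2-diphenyl-1,3-benzodioxol-4-yl)-3,7,8-trimethoxy-4-oxo-4H-chromen-5-yl pivalate | COc1cc(OC(=O)C(C)(C)C)c2c(=O)c(OC)c(-c3cccc4OC(c5ccccc5)(c5ccccc5)Oc34)oc2c1OC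
F8 | step 5 | 2,3,4-trimethoxy-6-(pivaloyloxy)benzoic acid | COc1cc(OC(=O)C(C)(C)C)c(C(=O)O)c(OC)c1OC
F9 | step 5 | 2,3,4-trimethoxy-6-(pivaloyloxy)benzoyl chloride | COc1cc(OC(=O)C(C)(C)C)c(C(Cl)=O)c(OC)c1OC
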